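Readings and results stem from a simulated flask for an exercise.

- Watch the partner. The autumn flask, followed so far, and the winter run differ in partner charge, and their plateaus differ with it.

| setting | autumn | winter | flask |
|---|---|---|---|
| substrate | 0.080 M | 0.080 M | 0.080 M |
| partner | 0.096 M | 0.14 M | 0.0960 M |
| initiator | 5.6 mM | 5.6 mM | 5.6 mM |
| remark | the very flask that is asked about, followed so far | run made earlier |  |
| time |  |  | 12 h |

- autumn (time / h: target / %): 0.667: 18.5; 2.00: 21.5; 3.00: 22.2; 5.00: 22.5; 8.00: 22.3
- winter (time / h: target / %): 1.00: 30.0; 2.00: 31.5; 3.00: 32.0; 4.00: 32.0; 5.00: 31.6

(scatter of a reading: 0.5 percentage points)

- birch: at 12 h add partner, 100% of the amount charged, then wait 25 h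
- cedar: change nothing and wait 25 h more
- oak: at 12 h add substrate, 50.0% of the amount charged, then wait 25 h
- alder: at 12 h take out 90% of the target then present, then wait 25 h

- target taken out counts as made
- what was read earlier has a scatter of 0.5 percentage points, one standard deviation
- additions bring no volume worth counting

- target, in percent of the substrate first charged, at 12 h
- the remedy with the largest gain of target, or "none" below 2 percentage points (birch / cedar / oak / alder / none)
- target present, with what was taken out counted in, in percent of the substrate first charged, after birch
- target present, with what was taken out counted in, in percent of the substrate first charged, after alder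

- The autumn plateau reads 22.3%, and this reckoning keeps that value for the autumn flask at 12 h.
- That plateau reads 0.186 as the partner share, target made per partner charged. The winter run reads 0.182, so the share holds across the two partner charges within the scatter.
- The loose bracket for birch runs from 22.3%, if added partner makes nothing, up to 100 percent of the substrate charged.
- The upper bound tightens to 44.7%: birch adds one more charge of partner to the autumn flask, reckoned at the same share.
- The lower bound tightens to 39.7% if the gain shrinks with the substrate left after the target already made.
- This tight bracket assumes that partner is the limiting reagent. The first autumn reading gives the stall a half-life of 0.262 h, much shorter than the 12 h wait.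
- The readings do not exclude a dying initiator, so choosing partner is a judgement. On that judgement the lower bound gives birch a gain of 17 percentage points against the 2 points threshold, while cedar, oak and alder add no partner and are reckoned to stay near 22.3%.
- The forecast gives 22.3% now, none as best remedy, 22.4% after birch and 22.3% after alder, holding that “its initiator is spent”, which puts its birch value below the tight bracket.
- The flask gives 22.1% now, birch as best remedy, 40.4% after birch and 22.1% after alder.

    initiator → 2 initiating radical (k = 0.0370 /h)
    substrate + initiating radical → chain carrier (k = 3.10 × 10⁷ /M/h)
    partner + chain carrier → target + initiating radical (k = 15000 /M/s)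
    2 initiating radical → ended chains A (k = 7.00 × 10⁶ /M/s)
    2 chain carrier → ended chains B (k = 6.30 × 10⁸ /M/s)
    partner ⇌ dormant form (K = 26.0, k = 0.0520 /h)
    partner → decomposed reagent (k = 2.20 /h)

- At 12 h the autumn flask holds 0% of its partner and 64.1% of its initiator. Its birch value lies inside the bracket, and the added partner shows a share of 0.152, lower than the autumn reading. The neighbouring flask has the same charges but 0.24 M of partner, so the partner share reckons it at 55.8%. That neighbour holds 0% of its partner at 12 h and gives 52.8%.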